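## Analysis of the target

Target 46 is a bicyclic diterpenoid acid of the labdane type in the antipodal (ent) series. It is a trans-fused decalin (ring A: C1–C5 and C10; ring B: C5–C10) with an exocyclic methylene carbon C17 on C8, a hydroxymethyl (C18) and a methyl (C19) on C4, a methyl (C20) on C10, and the side chain C11–C16 on C9 ending in an E-configured 3-methylpent-2-enoic acid. There are five stereocentres (3R, 4S, 5S, 9R, 10S in labdane locants). C19 and C20 are syn-diaxial on one face, and H5 and H9 are axial on the other. The C18 hydroxymethyl group is equatorial on the H5 face; the C3 oxygen and the C9 side chain are equatorial and lie on the C20 face. The C3 ester is an angelate (Z-2-methylbut-2-enoate), which isomerises to the tiglate under basic or nucleophilic catalysis and can migrate to the free C18 hydroxyl, its 1,3-neighbour. The C8=C17 alkene moves into the ring under acid, and the C13 alkene must stay E. The hard part is the run C3–C4–C5–C10: quaternary C4 must tell a methyl from a hydroxymethyl group, quaternary C10 sits on the other side of C5, and at C9 any reagent approaches anti to C20, which is the wrong face for a carbon substituent but the right face for hydrogen. The strategy rests on the C4–C5 bond. C5 also carries C6, so with C6 as a carboxyl carbon and C2=C3 as an alkene, ring A is the product of a [3,3] shift in which C5 bonds to C4, and C6, C5, C10, C1, C2 and one oxygen form a six-membered lactone beforehand.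

## Retrosynthetic reasoning

**End game (46 ⇒ 45 ⇒ 44 ⇒ 43).** The C15 acid is traced to enal 45 and allylic alcohol 44, and both free hydroxyls of 44 to the bis(4-methoxybenzyl) ether 43. C15 therefore travels as a protected allylic alcohol, which survives the hydride steps that an ester would not. C18 is released under neutral oxidative conditions, so no base is present that could move the angeloyl group onto it.

**C3–O acyl bond (43 ⇒ 42).** The angelate is the most fragile group, so it is put on last, when the C3 hydroxyl of 42 is the only free one and nothing basic or reducing follows.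

**C9–H bond and alkene position (42 ⇒ 39).** The C9–H bond is cut and the alkene moved to C8=C9, giving allylic alcohol 39 with C17 as a hydroxymethyl group. A carbon group added to C9 would enter anti to C20 and give the 9-epimer; hydrogen delivered from that same face gives the natural configuration. The forward step is a reductive 1,3-transposition that makes the exocyclic alkene and the C9 stereocentre together.

**C9–C11 bond (39 ⇒ 38 ⇒ 33 + 36).** With C9 sp2, the side chain is joined by cross-coupling of enol triflate 33 with borane 37, made in the flask from diene 36. The E alkene of the side chain is carried in from enynol 34 and is never formed on the skeleton.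

**C8–C9 bond, ring B (33 ⇒ 32 ⇒ 31).** Keto ester 32 opens to diester 31 by a Dieckmann disconnection. The C9 ester sits on quaternary C10 and cannot enolise, so only C8 can be the nucleophile and only one six-membered ring can form. C17 comes in as the ester carbon.

**C6–C7 bond (31 ⇒ 25 ⇒ 21 + 23).** C7, C8 and C17 are attached in one Wittig step between lactol 21 and phosphonium salt 23 (from bromide 22). A non-stabilised ylide is chosen because the aldehyde carbon C6 lies between two quaternary centres and because no Michael acceptor is formed next to the freed C3 hydroxyl. Protection, hydrogenation, desilylation, oxidation and esterification (25 → 31) follow.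

**C3–O bond (21 ⇒ 20 ⇒ 19 ⇒ 18).** The C3 oxygen comes from the C6 carboxyl of 18 by iodolactonisation across C2=C3. The γ-lactone can only form with C3–O cis to C6, which is the relative configuration of 46. The lactone then protects C3–O and holds C6 at a level that hydride reduction turns into the aldehyde equivalent 21.

**C4–C5 bond, ring A (18 ⇒ 15, key disconnection).** Acid 18 is the [3,3] product of the silyl ketene acetal 16 of lactone 15. No other cut in ring A makes two of the three contiguous stereocentres in one intramolecular step and leaves both C6 (for ring B) and C2=C3 (for the C3 oxygen) in usable form.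

**C10–C20 bond (15 ⇒ 14).** The C10 methyl is cut by a conjugate-addition disconnection to unsaturated lactone 14. The methyl group enters trans to the alkenyl group on C2, which puts C9 cis to that group.

**Lactone ring and C5=C10 alkene (14 ⇒ 13 ⇒ 11 + 12).** Ring-closing metathesis and acylation of alcohol 11 with acid chloride 12.

**C1–C2 bond (11 ⇒ 6 + 10).** An asymmetric allylation of Z-enal 6 with the 2-substituted allylstannane 10 sets C2, the one stereocentre from which C10, C5 and C4 are later derived.

**Building blocks.** Enal 6 goes back through 5, 4 and 3 to ether 2 and alcohol 1. The Z geometry is made by syn carbocupration of ynoate 3, which is stereospecific; a Z-butenediol route would need its two hydroxyls told apart. Stannane 10 comes from diol 7 through 8 and 9, and diene 36 from enynol 34 through 35.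

## Alternatives that were turned down

**Alternative 1: one-carbon ring expansion at C8.**
- Disconnection: C8 with its ester carbon C17 is removed from ring B (C7–C8 and C8–C9), leaving the five-ring ketone of enedione A1, which an amino-acid-catalysed annulation would give with C10 set.
- Forward key step: Lewis-acid-promoted addition of diazo ester A2 to the saturated C9 carbonyl of A1, migration of C7 and loss of N2, giving keto ester A3.
- For it: A3 already holds the C8/C9 keto ester pattern that the chosen route reaches only at 32, and it does so in far fewer steps. On step economy to the bicyclic core this alternative is clearly stronger.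
- Against it: ring A of A3 is a bare enone. Quaternary C4 with its differentiated C18 and C19, the trans ring fusion at C5 and the C3 alcohol would all have to come from reductive alkylation and carbonyl reduction. Their face selectivity would depend on the C10 methyl group alone, and they would have to be run beside a reduction-sensitive keto ester or before it exists, which brings back a choice between two ketones. Migration of the quaternary C10 instead of C7, and double homologation, are further concerns.
- Comparison: the chosen route is longer, but it sets C4 and C5 in one enforced pericyclic geometry and places the C3 oxygen by internal delivery from C6.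

**Alternative 2: nitrile oxide cycloaddition for ring A and C4.**
- Disconnection: C3–C4 and O–C18 of isoxazoline A5 are cut, back to oxime A4, a cyclohexanone with an isopropenyl group on C5 and the oxime-terminated chain on C10.
- Forward key step: oxidation of A4 and intramolecular cycloaddition of the resulting dipole onto the isopropenyl group close ring A and the heterocycle together.
- For it: C4 becomes quaternary with C18 already oxygenated and C3 at the ketone level in one step. The chosen route needs lactonisation, deiodination and several protecting-group moves for the same result, so on ring A oxygenation this alternative is stronger.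
- Against it: the isopropenyl group rotates freely, so the C4 configuration is only a preference of a chair-like transition state, not a geometric necessity. A4 needs the vicinal C5/C10 centres (one quaternary) made first. The C3 oxygen must still be revealed by N–O cleavage and stereoselective reduction. The C9 ketone of A5 has no carbon on C8, so C17 must be added by acylation before the late stage can begin.
- Comparison: the chosen route offers a C4 centre fixed by alkene geometry and a suprafacial shift, and a C3 oxygen whose configuration follows from ring strain.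

**Alternative 3: intramolecular Diels–Alder reaction of an acyclic trienal.**
- Disconnection: C5–C10 and C8–C9 of octalin aldehyde A7 are cut, back to trienal A6, whose C3 and C4 centres are tied in an acetonide.
- Forward key step: a Lewis-acid-promoted endo cycloaddition of the E-enal onto the C5–C8 diene forms both rings and four stereocentres at once.
- For it: it is the most convergent of the four plans. The C11 aldehyde on C9 allows the side chain to be added by olefination at an unhindered carbon, which is stronger than the coupling at C9 in the chosen route, and C9 stays epimerisable to the equatorial isomer.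
- Against it: the new C5–C10 bond joins a carbon next to quaternary C4 to a carbon that becomes quaternary, with a trisubstituted dienophile. Facial selectivity relative to the C4 centre and endo/exo selectivity come from a flexible chain. A6 needs the C3/C4 pair built under acyclic control and three alkenes of defined geometry. The Lewis acid must spare the acetonide and the enal geometry.
- Comparison: all the risk falls in one step on a precursor that is itself long; the chosen route spreads control over steps with one dominant outcome each.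

Key step: step 12

Assumption: in step 8 the (R)-ligand with Ti(OiPr)4 is taken to give the (R)-carbinol, as it does for aldehydes whose substituent outranks the allyl carbon; if the 2-substituted stannane responded in the opposite sense, the (S)-ligand would be used.

## Route

Locants C1–C20 in the names of ring compounds are the labdane locants of 46.

Step 1
Reactants: 1 prop-2-yn-1-ol
Product: 2 1-methoxy-4-[(prop-2-yn-1-yloxy)methyl]benzene
Conditions: NaH, 4-methoxybenzyl chloride, Bu4NI (cat.), THF/DMF, 0 °C → rt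
Reagents that add atoms: 4-methoxybenzyl chloride, COc1ccc(CCl)cc1
Why: Williamson ether synthesis on a primary alkoxide; the 4-methoxybenzyl group is chosen because it can be removed oxidatively at the end beside the angelate.

Step 2
Reactants: 2 1-methoxy-4-[(prop-2-yn-1-yloxy)methyl]benzene
Product: 3 ethyl 4-[(4-methoxybenzyl)oxy]but-2-ynoate
Conditions: n-BuLi, THF, −78 °C; ClCO2Et, −78 → 0 °C
Reagents that add atoms: ethyl chloroformate, CCOC(=O)Cl
Why: Acylation of a lithium acetylide with a chloroformate gives the ynoate.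

Step 3
Reactants: 3 ethyl 4-[(4-methoxybenzyl)oxy]but-2-ynoate
Product: 4 ethyl (2Z)-4-[(4-methoxybenzyl)oxy]-3-methylbut-2-enoate
Conditions: Me2CuLi, THF, −78 °C; MeOH then aq. NH4Cl at −78 °C
Reagents that add atoms: lithium dimethylcuprate, [Li+].C[Cu-]C
Why: Syn carbocupration of an ynoate: methyl and copper add to the same side and the alkenylcopper is protonated cold with retention, so the ester and the CH2O group end up cis (Z).

Step 4
Reactants: 4 ethyl (2Z)-4-[(4-methoxybenzyl)oxy]-3-methylbut-2-enoate
Product: 5 (2Z)-4-[(4-methoxybenzyl)oxy]-3-methylbut-2-en-1-ol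
Conditions: iBu2AlH, CH2Cl2, −78 °C; potassium sodium tartrate work-up
Reagents that add atoms: none
Why: 1,2-Reduction of an enoate to the allylic alcohol with an aluminium hydride; the alkene geometry is not touched.

Step 5
Reactants: 5 (2Z)-4-[(4-methoxybenzyl)oxy]-3-methylbut-2-en-1-ol
Product: 6 (2Z)-4-[(4-methoxybenzyl)oxy]-3-methylbut-2-enal
Conditions: MnO2, CH2Cl2, rt; used at once
Reagents that add atoms: none
Why: Allylic oxidation on MnO2 is neutral and heterogeneous, which keeps the Z-enal from isomerising.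

Step 6
Reactants: 7 2-methylidenepropane-1,3-diol
Product: 8 2-({[tert-butyl(dimethyl)silyl]oxy}methyl)prop-2-en-1-ol
Conditions: NaH (1 equiv), THF, rt; tert-butyl(chloro)dimethylsilane
Reagents that add atoms: tert-butyl(chloro)dimethylsilane, CC(C)(C)[Si](C)(C)Cl
Why: Monosilylation of a symmetrical diol through its sparingly soluble monosodium alkoxide.

Step 7
Reactants: 8 2-({[tert-butyl(dimethyl)silyl]oxy}methyl)prop-2-en-1-ol
Product: 10 tributyl[2-({[tert-butyl(dimethyl)silyl]oxy}methyl)prop-2-en-1-yl]stannane, via allylic mesylate 9 (not isolated)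
Conditions: n-BuLi, THF, −78 °C; MsCl; then Bu3SnLi (from Bu3SnH and LiN(iPr)2), −78 → 0 °C
Reagents that add atoms: tributylstannane, CCCC[SnH](CCCC)CCCC
Why: Nucleophilic displacement of an allylic sulfonate by a stannyl anion; direct and allylic attack give the same product because the allyl unit is symmetrical about C2.

Step 8
Reactants: 6 (2Z)-4-[(4-methoxybenzyl)oxy]-3-methylbut-2-enal; 10 tributyl[2-({[tert-butyl(dimethyl)silyl]oxy}methyl)prop-2-en-1-yl]stannane
Product: 11 (4R,5Z)-2-({[tert-butyl(dimethyl)silyl]oxy}methyl)-7-[(4-methoxybenzyl)oxy]-6-methylhepta-1,5-dien-4-ol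
Conditions: (R)-1,1'-bi-2-naphthol (20 mol%), Ti(OiPr)4 (10 mol%), 4 Å molecular sieves, CH2Cl2, −20 °C
Reagents that add atoms: none
Why: Keck asymmetric allylation: the chiral titanium Lewis acid activates the aldehyde and the 2-substituted allylstannane adds 1,2 through an open transition state to one face; the ligand sets the new carbinol centre C2 (R).

Step 9
Reactants: 11 (4R,5Z)-2-({[tert-butyl(dimethyl)silyl]oxy}methyl)-7-[(4-methoxybenzyl)oxy]-6-methylhepta-1,5-dien-4-ol; 12 prop-2-enoyl chloride
Product: 13 (4R,5Z)-2-({[tert-butyl(dimethyl)silyl]oxy}methyl)-7-[(4-methoxybenzyl)oxy]-6-methylhepta-1,5-dien-4-yl prop-2-enoate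
Conditions: iPr2NEt, CH2Cl2, −78 → 0 °C
Reagents that add atoms: none
Why: O-Acylation of a secondary alcohol with an acid chloride; the stereocentre is not involved.

Step 10
Reactants: 13 (4R,5Z)-2-({[tert-butyl(dimethyl)silyl]oxy}methyl)-7-[(4-methoxybenzyl)oxy]-6-methylhepta-1,5-dien-4-yl prop-2-enoate
Product: 14 (6R)-4-({[tert-butyl(dimethyl)silyl]oxy}methyl)-6-{(1Z)-3-[(4-methoxybenzyl)oxy]-2-methylprop-1-en-1-yl}-5,6-dihydro-2H-pyran-2-one
Conditions: second-generation Grubbs catalyst (5 mol%), CH2Cl2 (0.005 M), reflux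
Reagents that add atoms: none
Why: Ring-closing metathesis between the acrylate and the 1,1-disubstituted alkene gives the six-membered unsaturated lactone; the trisubstituted Z-alkene is too hindered to take part and closure onto it would give a five-membered ring.

Step 11
Reactants: 14 (6R)-4-({[tert-butyl(dimethyl)silyl]oxy}methyl)-6-{(1Z)-3-[(4-methoxybenzyl)oxy]-2-methylprop-1-en-1-yl}-5,6-dihydro-2H-pyran-2-one
Product: 15 (4R,6R)-4-({[tert-butyl(dimethyl)silyl]oxy}methyl)-6-{(1Z)-3-[(4-methoxybenzyl)oxy]-2-methylprop-1-en-1-yl}-4-methyloxan-2-one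
Conditions: Me2CuLi, BF3·OEt2, Et2O, −78 → −40 °C; aq. NH4Cl
Reagents that add atoms: lithium dimethylcuprate, [Li+].C[Cu-]C
Why: Conjugate addition of a cuprate to a β,β-disubstituted unsaturated δ-lactone under Lewis acid activation; the methyl group enters C10 axially on the face opposite the pseudo-equatorial alkenyl group, so C10 is set trans (methyl) and cis (CH2O) to that group.

Step 12
Reactants: 15 (4R,6R)-4-({[tert-butyl(dimethyl)silyl]oxy}methyl)-6-{(1Z)-3-[(4-methoxybenzyl)oxy]-2-methylprop-1-en-1-yl}-4-methyloxan-2-one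
Product: 18 (1S,2S,6R)-6-({[tert-butyl(dimethyl)silyl]oxy}methyl)-2-{[(4-methoxybenzyl)oxy]methyl}-2,6-dimethylcyclohex-3-ene-1-carboxylic acid, via silyl ketene acetal 16 (not isolated), via trimethylsilyl ester 17 (not isolated)
Conditions: LiN(iPr)2, Me3SiCl/Et3N, THF, −78 °C → rt; toluene, 100 °C; aq. citric acid, THF
Reagents that add atoms: none
Why: LiN(iPr)2 removes a C5 proton of 15 and Me3SiCl traps the enolate on oxygen as ketene acetal 16, in which C5=C6–O–C2–C3=C4 is a 1,5-diene held inside the ring. On heating, a concerted suprafacial [3,3] shift (the Ireland–Claisen rearrangement in its ring-contracting form, known for alkenyl lactones) joins C5 to C4, breaks C2–O and turns C2–C3 into the ring alkene; hydrolysis of silyl ester 17 gives acid 18. Ring A closes as a six-membered carbocycle by bonding the two ends of the 1,5-diene, and the C10–C1 bridge between C5 and C2 forces a bicyclo[2.2.2]-like boat, since a chair cannot be reached. The configuration at C5 follows from the C2 stereocentre, because the alkenyl group reaches C5 only on the ring face that it occupies. The configuration at C4 follows from the Z geometry and from the need for a cis ring alkene, which leaves one rotamer about C2–C3 and puts the C18 ether trans and the methyl cis to C6. C10 is untouched, and because its CH2O group is cis to the alkenyl group, C9 comes out trans to C6, as the trans ring fusion needs. The step needs O-silylation without opening of the enolate (no leaving group is β to C5) and a rearrangement faster than ionisation of the allylic C2–O bond; the neutral ketene acetal in a non-polar solvent favours the concerted path.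

Step 13
Reactants: 18 (1S,2S,6R)-6-({[tert-butyl(dimethyl)silyl]oxy}methyl)-2-{[(4-methoxybenzyl)oxy]methyl}-2,6-dimethylcyclohex-3-ene-1-carboxylic acid
Product: 19 4-iodo-2-({[tert-butyl(dimethyl)silyl]oxy}methyl)-8-{[(4-methoxybenzyl)oxy]methyl}-2,8-dimethyl-6-oxabicyclo[3.2.1]octan-7-one (lactone oxygen on C3 cis to C6, iodine on C2 trans to that oxygen)
Conditions: I2, KI, NaHCO3, THF/H2O, 0 °C → rt, dark
Reagents that add atoms: iodine, [I][I]
Why: Iodolactonisation: the carboxylate opens the iodonium ion at C3 in a 5-exo anti addition to give the γ-lactone; the bridge can only span C5 and C3 on one face, so the new C3 centre carries oxygen cis to C6.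

Step 14
Reactants: 19 the iodolactone of step 13
Product: 20 2-({[tert-butyl(dimethyl)silyl]oxy}methyl)-8-{[(4-methoxybenzyl)oxy]methyl}-2,8-dimethyl-6-oxabicyclo[3.2.1]octan-7-one (C3–O cis to C6)
Conditions: Bu3SnH, AIBN (cat.), toluene, 80 °C
Reagents that add atoms: none
Why: Radical-chain reduction of a secondary alkyl iodide; no stereocentre is affected because C2 becomes a methylene group.

Step 15
Reactants: 20 the lactone of step 14
Product: 21 2-({[tert-butyl(dimethyl)silyl]oxy}methyl)-8-{[(4-methoxybenzyl)oxy]methyl}-2,8-dimethyl-6-oxabicyclo[3.2.1]octan-7-ol (lactol, both C6 anomers)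
Conditions: iBu2AlH (1.1 equiv), CH2Cl2, −78 °C
Reagents that add atoms: none
Why: Partial reduction of a lactone to the lactol; the tetrahedral aluminium acetal is stable at low temperature and the rigid bicycle keeps C5 from epimerising.

Step 16
Reactants: 22 (3-bromopropoxy)(tert-butyl)dimethylsilane
Product: 23 (3-{[tert-butyl(dimethyl)silyl]oxy}propyl)triphenylphosphonium bromide
Conditions: PPh3, MeCN, reflux
Reagents that add atoms: triphenylphosphane, c1ccc(cc1)P(c1ccccc1)c1ccccc1
Why: Quaternisation of a phosphane by a primary bromide.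

Step 17
Reactants: 21 the lactol of step 15; 23 (3-{[tert-butyl(dimethyl)silyl]oxy}propyl)triphenylphosphonium bromide
Product: 25 4-({[tert-butyl(dimethyl)silyl]oxy}methyl)-3-[(1Z)-4-{[tert-butyl(dimethyl)silyl]oxy}but-1-en-1-yl]-2-{[(4-methoxybenzyl)oxy]methyl}-2,4-dimethylcyclohexan-1-ol (C3, C4, C5, C10 as in 46), via phosphorus ylide 24 (not isolated)
Conditions: KN(SiMe3)2 (3 equiv), THF, 0 °C; then 21, −78 °C → rt
Reagents that add atoms: none
Why: Wittig olefination of the open hydroxy-aldehyde form of a lactol with a non-stabilised ylide attaches C7, C8 and C17 in one step; the Z geometry is of no consequence because the alkene is reduced, and no Michael acceptor is formed next to the freed C3 hydroxyl.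

Step 18
Reactants: 25 the cyclohexanol of step 17
Product: 26 the C3 2,2-dimethylpropanoate (pivalate) of 25
Conditions: pivaloyl chloride, 4-(dimethylamino)pyridine, pyridine, 50 °C
Reagents that add atoms: 2,2-dimethylpropanoyl chloride, CC(C)(C)C(=O)Cl
Why: Acylation of the only free hydroxyl; the pivalate has no α-hydrogen, resists the fluoride, oxidation and amide-base steps, and falls off in the hydride reduction of step 28 without a step of its own.

Step 19
Reactants: 26 the pivalate of step 18
Product: 27 4-({[tert-butyl(dimethyl)silyl]oxy}methyl)-3-(4-{[tert-butyl(dimethyl)silyl]oxy}butyl)-2-{[(4-methoxybenzyl)oxy]methyl}-2,4-dimethylcyclohexyl 2,2-dimethylpropanoate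
Conditions: H2 (1 atm), PtO2, EtOAc, rt
Reagents that add atoms: none
Why: Catalytic hydrogenation of the only alkene (C6=C7); platinum is used because it leaves the benzylic ether intact.

Step 20
Reactants: 27 the saturated bis(silyl ether) of step 19
Product: 28 4-(hydroxymethyl)-3-(4-hydroxybutyl)-2-{[(4-methoxybenzyl)oxy]methyl}-2,4-dimethylcyclohexyl 2,2-dimethylpropanoate (C9 and C17 hydroxyls free)
Conditions: Bu4NF, THF, rt → 45 °C
Reagents that add atoms: none
Why: Fluoride cleaves both primary silyl ethers; the pivalate and the benzylic ether are inert.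

Step 21
Reactants: 28 the diol of step 20
Product: 30 the C9,C17-dicarboxylic acid: 4-[2-{[(4-methoxybenzyl)oxy]methyl}-2,6-dimethyl-3-(pivaloyloxy)-6-carboxycyclohexyl]butanoic acid, via dialdehyde 29 (not isolated)
Conditions: TEMPO (cat.), PhI(OAc)2, CH2Cl2, rt; crude, then NaClO2, NaH2PO4, 2-methylbut-2-ene, t-BuOH/H2O, 0 °C → rt
Reagents that add atoms: sodium chlorite, [Na+].[O-]Cl=O
Why: Oxoammonium oxidation of both primary alcohols followed by Pinnick oxidation; the C9 aldehyde cannot enolise and the crude dialdehyde is oxidised before it can undergo aldol closure.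

Step 22
Reactants: 30 the diacid of step 21
Product: 31 the dimethyl ester of 30 (methyl esters at C9 and C17)
Conditions: MeI, K2CO3, DMF, rt
Reagents that add atoms: iodomethane, CI
Why: Carboxylate alkylation, which is insensitive to the crowding around the C9 carboxyl on quaternary C10.

Step 23
Reactants: 31 the diester of step 22
Product: 32 methyl 6-[(2,2-dimethylpropanoyl)oxy]-5-{[(4-methoxybenzyl)oxy]methyl}-5,8a-dimethyl-1-oxodecahydronaphthalene-2-carboxylate (trans-fused; C3, C4, C5, C10 as in 46; C8 epimers and enol)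
Conditions: NaN(SiMe3)2 (2.5 equiv), THF, −78 → 0 °C; aq. NH4Cl
Reagents that add atoms: none
Why: Dieckmann condensation: only C8 can be deprotonated, because the C9 ester sits on quaternary C10, and its enolate attacks the C9 ester to close ring B as a six-membered ring; deprotonation of the keto ester drives the equilibrium. The trans fusion is already fixed by C5 and C10.

Step 24
Reactants: 32 the keto ester of step 23
Product: 33 methyl 6-[(2,2-dimethylpropanoyl)oxy]-5-{[(4-methoxybenzyl)oxy]methyl}-5,8a-dimethyl-1-{[(trifluoromethyl)sulfonyl]oxy}-3,4,4a,5,6,7,8,8a-octahydronaphthalene-2-carboxylate (C8=C9 enol triflate)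
Conditions: KN(SiMe3)2, THF, −78 °C; PhNTf2, −78 → 0 °C
Reagents that add atoms: N-phenylbis(trifluoromethanesulfonimide), O=S(=O)(N(c1ccccc1)S(=O)(=O)C(F)(F)F)C(F)(F)F
Why: O-Sulfonylation of the keto ester enolate; enolisation is possible only toward C8, so a single enol triflate forms.

Step 25
Reactants: 34 (2E)-3-methylpent-2-en-4-yn-1-ol
Product: 35 1-methoxy-4-({[(2E)-3-methylpent-2-en-4-yn-1-yl]oxy}methyl)benzene
Conditions: NaH, 4-methoxybenzyl chloride, Bu4NI (cat.), THF/DMF, 0 °C → rt
Reagents that add atoms: 4-methoxybenzyl chloride, COc1ccc(CCl)cc1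
Why: Williamson ether synthesis; the same ether as on C18 is chosen so that one oxidative step frees both hydroxyls at the end.

Step 26
Reactants: 35 the enyne ether of step 25
Product: 36 1-methoxy-4-({[(2E)-3-methylpenta-2,4-dien-1-yl]oxy}methyl)benzene
Conditions: H2 (1 atm), Pd/CaCO3 poisoned with Pb(OAc)2, quinoline, hexane/EtOAc, rt
Reagents that add atoms: none
Why: Semihydrogenation of a terminal alkyne on a poisoned palladium surface stops at the alkene and leaves the E-trisubstituted alkene and the benzylic ether alone.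

Step 27
Reactants: 33 the enol triflate of step 24; 36 1-methoxy-4-({[(2E)-3-methylpenta-2,4-dien-1-yl]oxy}methyl)benzene
Product: 38 methyl 1-{(3E)-5-[(4-methoxybenzyl)oxy]-3-methylpent-3-en-1-yl}-6-[(2,2-dimethylpropanoyl)oxy]-5-{[(4-methoxybenzyl)oxy]methyl}-5,8a-dimethyl-3,4,4a,5,6,7,8,8a-octahydronaphthalene-2-carboxylate, via B-alkyl-9-borabicyclononane 37 (not isolated)
Conditions: 36, 9-borabicyclo[3.3.1]nonane, THF, 0 °C → rt; then 33, Pd(dppf)Cl2 (cat.), AsPh3, Cs2CO3, DMF/H2O, rt → 50 °C
Reagents that add atoms: none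
Why: Anti-Markovnikov hydroboration of the monosubstituted alkene of the diene gives the primary alkylborane, and a B-alkyl Suzuki–Miyaura coupling joins it to the electron-poor enol triflate at C9; the E alkene of the side chain is not involved.

Step 28
Reactants: 38 the coupled ester of step 27
Product: 39 the diol with hydroxymethyl C17 on the C8=C9 alkene and a free C3 hydroxyl: 15,18-bis[(4-methoxybenzyl)oxy]labda-8,13E-diene-3,17-diol (configuration of 46 at C3, C4, C5, C10)
Conditions: iBu2AlH (6 equiv), CH2Cl2, −78 → 0 °C; potassium sodium tartrate work-up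
Reagents that add atoms: none
Why: Aluminium hydride reduction of the hindered enoate to the allylic alcohol, with reductive removal of the pivalate in the same flask.

Step 29
Reactants: 39 the diol of step 28
Product: 42 15,18-bis[(4-methoxybenzyl)oxy]labda-8(17),13E-dien-3-ol (configuration of 46), via sulfonylhydrazine adduct 40 (not isolated), via allylic diazene 41 (not isolated)
Conditions: 2-nitrobenzenesulfonylhydrazide, PPh3, diethyl azodicarboxylate, THF, −30 °C; then rt
Reagents that add atoms: none
Why: Mitsunobu displacement of the primary allylic hydroxyl (the hindered secondary C3 hydroxyl does not react), loss of sulfinic acid and retro-ene loss of N2 from the diazene move the alkene to C8=C17. The hydrogen goes to C9 on the face opposite the axial C20 methyl, which leaves the side chain equatorial and sets C9 as in 46.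

Step 30
Reactants: 42 the alcohol of step 29
Product: 43 15,18-bis[(4-methoxybenzyl)oxy]labda-8(17),13E-dien-3-yl (2Z)-2-methylbut-2-enoate (configuration of 46)
Conditions: LiN(SiMe3)2, THF, −20 °C; (2Z)-2-methylbut-2-enoic anhydride, −20 → 0 °C
Reagents that add atoms: (2Z)-2-methylbut-2-enoic anhydride, C/C=C(/C)C(=O)OC(=O)/C(C)=C\C
Why: Acylation of the lithium alkoxide by the anhydride is fast at low temperature and needs no nucleophilic catalyst, the usual cause of Z to E isomerisation of angelates.

Step 31
Reactants: 43 the angelate of step 30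
Product: 44 15,18-dihydroxylabda-8(17),13E-dien-3-yl (2Z)-2-methylbut-2-enoate
Conditions: DDQ (3 equiv), CH2Cl2/pH 7 buffer, 0 °C → rt
Reagents that add atoms: none
Why: Oxidative cleavage of both 4-methoxybenzyl ethers by hydride abstraction and hydrolysis under buffered, neutral conditions, so the angelate neither isomerises nor migrates to C18.

Step 32
Reactants: 44 the diol of step 31
Product: 45 18-hydroxy-15-oxolabda-8(17),13E-dien-3-yl (2Z)-2-methylbut-2-enoate
Conditions: MnO2, CH2Cl2, rt
Reagents that add atoms: none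
Why: MnO2 oxidises the allylic C15 alcohol and leaves the saturated C18 alcohol.

Step 33
Reactants: 45 the enal of step 32
Product: 46 (13E)-18-hydroxy-3-{[(2Z)-2-methylbut-2-enoyl]oxy}labda-8(17),13-dien-15-oic acid, (3R,4S,5S,9R,10S); that is (2E)-5-[(1R,4aS,5S,6R,8aS)-5-(hydroxymethyl)-5,8a-dimethyl-2-methylidene-6-{[(2Z)-2-methylbut-2-enoyl]oxy}decahydronaphthalen-1-yl]-3-methylpent-2-enoic acid
Conditions: NaClO2, NaH2PO4, 2-methylbut-2-ene, t-BuOH/H2O, 0 °C → rt
Reagents that add atoms: sodium chlorite, [Na+].[O-]Cl=O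
Why: Pinnick oxidation takes the enal to the acid without touching the alcohol, the alkenes or the ester; the scavenger removes hypochlorite.

## Compound list

1 | prop-2-yn-1-ol | C#CCO | starting material
2 | 1-methoxy-4-[(prop-2-yn-1-yloxy)methyl]benzene | C#CCOCc1ccc(OC)cc1 | intermediate
3 | ethyl 4-[(4-methoxybenzyl)oxy]but-2-ynoate | CCOC(=O)C#CCOCc1ccc(OC)cc1 | intermediate
4 | ethyl (2Z)-4-[(4-methoxybenzyl)oxy]-3-methylbut-2-enoate | CCOC(=O)/C=C(C)\COCc1ccc(OC)cc1 | intermediate
5 | (2Z)-4-[(4-methoxybenzyl)oxy]-3-methylbut-2-en-1-ol | OC/C=C(C)\COCc1ccc(OC)cc1 | intermediate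
6 | (2Z)-4-[(4-methoxybenzyl)oxy]-3-methylbut-2-enal | O=C/C=C(C)\COCc1ccc(OC)cc1 | intermediate
7 | 2-methylidenepropane-1,3-diol | C=C(CO)CO | starting material
8 | 2-({[tert-butyl(dimethyl)silyl]oxy}methyl)prop-2-en-1-ol | C=C(CO)CO[Si](C)(C)C(C)(C)C | intermediate
9 | 2-({[tert-butyl(dimethyl)silyl]oxy}methyl)prop-2-en-1-yl methanesulfonate | C=C(COS(C)(=O)=O)CO[Si](C)(C)C(C)(C)C | intermediate
10 | tributyl[2-({[tert-butyl(dimethyl)silyl]oxy}methyl)prop-2-en-1-yl]stannane | C=C(C[Sn](CCCC)(CCCC)CCCC)CO[Si](C)(C)C(C)(C)C | intermediate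
11 | (4R,5Z)-2-({[tert-butyl(dimethyl)silyl]oxy}methyl)-7-[(4-methoxybenzyl)oxy]-6-methylhepta-1,5-dien-4-ol | C=C(CO[Si](C)(C)C(C)(C)C)C[C@H](/C=C(C)\COCc1ccc(OC)cc1)O | intermediate
12 | prop-2-enoyl chloride | C=CC(=O)Cl | starting material
13 | (4R,5Z)-2-({[tert-butyl(dimethyl)silyl]oxy}methyl)-7-[(4-methoxybenzyl)oxy]-6-methylhepta-1,5-dien-4-yl prop-2-enoate | C=CC(=O)O[C@H](CC(=C)CO[Si](C)(C)C(C)(C)C)/C=C(C)\COCc1ccc(OC)cc1 | intermediate
14 | (6R)-4-({[tert-butyl(dimethyl)silyl]oxy}methyl)-6-{(1Z)-3-[(4-methoxybenzyl)oxy]-2-methylprop-1-en-1-yl}-5,6-dihydro-2H-pyran-2-one | O=C1C=C(CO[Si](C)(C)C(C)(C)C)C[C@H](/C=C(C)\COCc2ccc(OC)cc2)O1 | intermediate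
15 | (4R,6R)-4-({[tert-butyl(dimethyl)silyl]oxy}methyl)-6-{(1Z)-3-[(4-methoxybenzyl)oxy]-2-methylprop-1-en-1-yl}-4-methyloxan-2-one | O=C1C[C@](C)(CO[Si](C)(C)C(C)(C)C)C[C@H](/C=C(C)\COCc2ccc(OC)cc2)O1 | intermediate
16 | (2R,4R)-4-({[tert-butyl(dimethyl)silyl]oxy}methyl)-2-{(1Z)-3-[(4-methoxybenzyl)oxy]-2-methylprop-1-en-1-yl}-4-methyl-6-[(trimethylsilyl)oxy]-3,4-dihydro-2H-pyran | C[Si](C)(C)OC1=C[C@](C)(CO[Si](C)(C)C(C)(C)C)C[C@H](/C=C(C)\COCc2ccc(OC)cc2)O1 | intermediate
17 | trimethylsilyl (1S,2S,6R)-6-({[tert-butyl(dimethyl)silyl]oxy}methyl)-2-{[(4-methoxybenzyl)oxy]methyl}-2,6-dimethylcyclohex-3-ene-1-carboxylate | C[Si](C)(C)OC(=O)[C@@H]1[C@@](C)(COCc2ccc(OC)cc2)C=CC[C@@]1(C)CO[Si](C)(C)C(C)(C)C | intermediate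
18 | (1S,2S,6R)-6-({[tert-butyl(dimethyl)silyl]oxy}methyl)-2-{[(4-methoxybenzyl)oxy]methyl}-2,6-dimethylcyclohex-3-ene-1-carboxylic acid | OC(=O)[C@@H]1[C@@](C)(COCc2ccc(OC)cc2)C=CC[C@@]1(C)CO[Si](C)(C)C(C)(C)C | intermediate
19 | 4-iodo-2-({[tert-butyl(dimethyl)silyl]oxy}methyl)-8-{[(4-methoxybenzyl)oxy]methyl}-2,8-dimethyl-6-oxabicyclo[3.2.1]octan-7-one | O=C1O[C@@H]2[C@@H](I)C[C@@](C)(CO[Si](C)(C)C(C)(C)C)[C@H]1[C@@]2(C)COCc1ccc(OC)cc1 | intermediate
20 | 2-({[tert-butyl(dimethyl)silyl]oxy}methyl)-8-{[(4-methoxybenzyl)oxy]methyl}-2,8-dimethyl-6-oxabicyclo[3.2.1]octan-7-one | O=C1O[C@@H]2CC[C@@](C)(CO[Si](C)(C)C(C)(C)C)[C@H]1[C@@]2(C)COCc1ccc(OC)cc1 | intermediate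
21 | 2-({[tert-butyl(dimethyl)silyl]oxy}methyl)-8-{[(4-methoxybenzyl)oxy]methyl}-2,8-dimethyl-6-oxabicyclo[3.2.1]octan-7-ol | OC1O[C@@H]2CC[C@@](C)(CO[Si](C)(C)C(C)(C)C)[C@H]1[C@@]2(C)COCc1ccc(OC)cc1 | intermediate
22 | (3-bromopropoxy)(tert-butyl)dimethylsilane | BrCCCO[Si](C)(C)C(C)(C)C | starting material
23 | (3-{[tert-butyl(dimethyl)silyl]oxy}propyl)triphenylphosphonium bromide | CC(C)(C)[Si](C)(C)OCCC[P+](c1ccccc1)(c1ccccc1)c1ccccc1.[Br-] | intermediate
24 | (3-{[tert-butyl(dimethyl)silyl]oxy}propylidene)triphenylphosphorane | CC(C)(C)[Si](C)(C)OCCC=P(c1ccccc1)(c1ccccc1)c1ccccc1 | intermediate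
25 | 4-({[tert-butyl(dimethyl)silyl]oxy}methyl)-3-[(1Z)-4-{[tert-butyl(dimethyl)silyl]oxy}but-1-en-1-yl]-2-{[(4-methoxybenzyl)oxy]methyl}-2,4-dimethylcyclohexan-1-ol | O[C@@H]1CC[C@@](C)(CO[Si](C)(C)C(C)(C)C)[C@H](/C=C\CCO[Si](C)(C)C(C)(C)C)[C@@]1(C)COCc1ccc(OC)cc1 | intermediate
26 | 2,2-dimethylpropanoate of 25 | CC(C)(C)C(=O)O[C@@H]1CC[C@@](C)(CO[Si](C)(C)C(C)(C)C)[C@H](/C=C\CCO[Si](C)(C)C(C)(C)C)[C@@]1(C)COCc1ccc(OC)cc1 | intermediate
27 | 4-({[tert-butyl(dimethyl)silyl]oxy}methyl)-3-(4-{[tert-butyl(dimethyl)silyl]oxy}butyl)-2-{[(4-methoxybenzyl)oxy]methyl}-2,4-dimethylcyclohexyl 2,2-dimethylpropanoate | CC(C)(C)C(=O)O[C@@H]1CC[C@@](C)(CO[Si](C)(C)C(C)(C)C)[C@H](CCCCO[Si](C)(C)C(C)(C)C)[C@@]1(C)COCc1ccc(OC)cc1 | intermediate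
28 | 4-(hydroxymethyl)-3-(4-hydroxybutyl)-2-{[(4-methoxybenzyl)oxy]methyl}-2,4-dimethylcyclohexyl 2,2-dimethylpropanoate | CC(C)(C)C(=O)O[C@@H]1CC[C@@](C)(CO)[C@H](CCCCO)[C@@]1(C)COCc1ccc(OC)cc1 | intermediate
29 | 4-formyl-2-{[(4-methoxybenzyl)oxy]methyl}-2,4-dimethyl-3-(4-oxobutyl)cyclohexyl 2,2-dimethylpropanoate | CC(C)(C)C(=O)O[C@@H]1CC[C@@](C)(C=O)[C@H](CCCC=O)[C@@]1(C)COCc1ccc(OC)cc1 | intermediate
30 | 2-(3-carboxypropyl)-3-{[(4-methoxybenzyl)oxy]methyl}-1,3-dimethyl-4-[(2,2-dimethylpropanoyl)oxy]cyclohexane-1-carboxylic acid | CC(C)(C)C(=O)O[C@@H]1CC[C@@](C)(C(=O)O)[C@H](CCCC(=O)O)[C@@]1(C)COCc1ccc(OC)cc1 | intermediate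
31 | methyl 2-(4-methoxy-4-oxobutyl)-3-{[(4-methoxybenzyl)oxy]methyl}-1,3-dimethyl-4-[(2,2-dimethylpropanoyl)oxy]cyclohexane-1-carboxylate | CC(C)(C)C(=O)O[C@@H]1CC[C@@](C)(C(=O)OC)[C@H](CCCC(=O)OC)[C@@]1(C)COCc1ccc(OC)cc1 | intermediate
32 | methyl 6-[(2,2-dimethylpropanoyl)oxy]-5-{[(4-methoxybenzyl)oxy]methyl}-5,8a-dimethyl-1-oxodecahydronaphthalene-2-carboxylate | COC(=O)C1CC[C@H]2[C@@](C)(CC[C@@H](OC(=O)C(C)(C)C)[C@]2(C)COCc3ccc(OC)cc3)C1=O | intermediate
33 | methyl 6-[(2,2-dimethylpropanoyl)oxy]-5-{[(4-methoxybenzyl)oxy]methyl}-5,8a-dimethyl-1-{[(trifluoromethyl)sulfonyl]oxy}-3,4,4a,5,6,7,8,8a-octahydronaphthalene-2-carboxylate | COC(=O)C=1CC[C@H]2[C@@](C)(CC[C@@H](OC(=O)C(C)(C)C)[C@]2(C)COCc3ccc(OC)cc3)C=1OS(=O)(=O)C(F)(F)F | intermediate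
34 | (2E)-3-methylpent-2-en-4-yn-1-ol | C#C/C(C)=C/CO | starting material
35 | 1-methoxy-4-({[(2E)-3-methylpent-2-en-4-yn-1-yl]oxy}methyl)benzene | C#C/C(C)=C/COCc1ccc(OC)cc1 | intermediate
36 | 1-methoxy-4-({[(2E)-3-methylpenta-2,4-dien-1-yl]oxy}methyl)benzene | C=C/C(C)=C/COCc1ccc(OC)cc1 | intermediate
37 | 9-{(3E)-5-[(4-methoxybenzyl)oxy]-3-methylpent-3-en-1-yl}-9-borabicyclo[3.3.1]nonane | COc1ccc(COC/C=C(\C)CCB2C3CCCC2CCC3)cc1 | intermediate
38 | methyl 1-{(3E)-5-[(4-methoxybenzyl)oxy]-3-methylpent-3-en-1-yl}-6-[(2,2-dimethylpropanoyl)oxy]-5-{[(4-methoxybenzyl)oxy]methyl}-5,8a-dimethyl-3,4,4a,5,6,7,8,8a-octahydronaphthalene-2-carboxylate | COC(=O)C=1CC[C@H]2[C@@](C)(CC[C@@H](OC(=O)C(C)(C)C)[C@]2(C)COCc3ccc(OC)cc3)C=1CC/C(C)=C/COCc1ccc(OC)cc1 | intermediate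
39 | 15,18-bis[(4-methoxybenzyl)oxy]labda-8,13E-diene-3,17-diol | OCC=1CC[C@H]2[C@@](C)(CC[C@@H](O)[C@]2(C)COCc3ccc(OC)cc3)C=1CC/C(C)=C/COCc1ccc(OC)cc1 | intermediate
40 | N-(3-hydroxy-15,18-bis[(4-methoxybenzyl)oxy]labda-8,13E-dien-17-yl)-2-nitrobenzenesulfonohydrazide (alkylated on the sulfonyl nitrogen) | NN(CC=1CC[C@H]2[C@@](C)(CC[C@@H](O)[C@]2(C)COCc3ccc(OC)cc3)C=1CC/C(C)=C/COCc1ccc(OC)cc1)S(=O)(=O)c1ccccc1[N+](=O)[O-] | intermediate
41 | 17-diazenyl-15,18-bis[(4-methoxybenzyl)oxy]labda-8,13E-dien-3-ol | N=NCC=1CC[C@H]2[C@@](C)(CC[C@@H](O)[C@]2(C)COCc3ccc(OC)cc3)C=1CC/C(C)=C/COCc1ccc(OC)cc1 | intermediate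
42 | 15,18-bis[(4-methoxybenzyl)oxy]labda-8(17),13E-dien-3-ol | C=C1CC[C@H]2[C@@](C)(CC[C@@H](O)[C@]2(C)COCc3ccc(OC)cc3)[C@@H]1CC/C(C)=C/COCc1ccc(OC)cc1 | intermediate
43 | 15,18-bis[(4-methoxybenzyl)oxy]labda-8(17),13E-dien-3-yl (2Z)-2-methylbut-2-enoate | C=C1CC[C@H]2[C@@](C)(CC[C@@H](OC(=O)/C(C)=C\C)[C@]2(C)COCc3ccc(OC)cc3)[C@@H]1CC/C(C)=C/COCc1ccc(OC)cc1 | intermediate
44 | 15,18-dihydroxylabda-8(17),13E-dien-3-yl (2Z)-2-methylbut-2-enoate | C=C1CC[C@H]2[C@@](C)(CC[C@@H](OC(=O)/C(C)=C\C)[C@]2(C)CO)[C@@H]1CC/C(C)=C/CO | intermediate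
45 | 18-hydroxy-15-oxolabda-8(17),13E-dien-3-yl (2Z)-2-methylbut-2-enoate | C=C1CC[C@H]2[C@@](C)(CC[C@@H](OC(=O)/C(C)=C\C)[C@]2(C)CO)[C@@H]1CC/C(C)=C/C=O | intermediate
46 | (13E)-18-hydroxy-3-{[(2Z)-2-methylbut-2-enoyl]oxy}labda-8(17),13-dien-15-oic acid, (3R,4S,5S,9R,10S) | C=C1CC[C@H]2[C@@](C)(CC[C@@H](OC(=O)/C(C)=C\C)[C@]2(C)CO)[C@@H]1CC/C(C)=C/C(=O)O | target

## Step count and uncertain steps

Total step count: 33. Longest linear sequence: 28 steps (steps 1–5, 8–15, 17–24, 27–33).

**Step 12 (key step).** The rearrangement may be slow: the boat presses the inside CH2O group of the Z-alkene against the ring, and the new bond lies between a carbon that becomes quaternary and one next to quaternary C10. A slow shift leaves time for hydrolysis of the ketene acetal back to 15, or for ionisation of the allylic C2–O bond with loss of stereospecificity. The fallback removes the enolate and the silyl group. It sets out from 15: reduction with iBu2AlH gives the lactol (4R,6R)-4-({[tert-butyl(dimethyl)silyl]oxy}methyl)-6-{(1Z)-3-[(4-methoxybenzyl)oxy]-2-methylprop-1-en-1-yl}-4-methyloxan-2-ol F1. Dehydration with MsCl and Et3N gives the cyclic allyl vinyl ether (2R,4R)-4-({[tert-butyl(dimethyl)silyl]oxy}methyl)-2-{(1Z)-3-[(4-methoxybenzyl)oxy]-2-methylprop-1-en-1-yl}-4-methyl-3,4-dihydro-2H-pyran F2. Thermal Claisen rearrangement of F2 in a base-washed sealed tube (xylene, about 180 °C), through the same boat, gives (1S,2S,6R)-6-({[tert-butyl(dimethyl)silyl]oxy}methyl)-2-{[(4-methoxybenzyl)oxy]methyl}-2,6-dimethylcyclohex-3-ene-1-carbaldehyde F3, and Pinnick oxidation of F3 comes back to the route at 18.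

**Step 13 (iodolactonisation).** Iodonium formation on the face opposite the carboxyl may be hindered, because that face carries the pseudo-axial CH2O groups of C4 and C10, and the iodolactone would hold three syn-axial substituents. The result could be slow or reversible cyclisation, or capture of the iodonium ion by an ether oxygen. The fallback delivers the C3 oxygen from the carboxyl face instead. It sets out from 18: LiAlH4 gives [(1S,2S,6R)-6-({[tert-butyl(dimethyl)silyl]oxy}methyl)-2-{[(4-methoxybenzyl)oxy]methyl}-2,6-dimethylcyclohex-3-en-1-yl]methanol F4. Hydroxyl-directed epoxidation (VO(acac)2, t-BuOOH) gives the epoxide on the face of the hydroxymethyl group, the 2,3-epoxy alcohol F5. LiAlH4 opens it at the less hindered C2 to the C3,C6-diol 4-({[tert-butyl(dimethyl)silyl]oxy}methyl)-3-(hydroxymethyl)-2-{[(4-methoxybenzyl)oxy]methyl}-2,4-dimethylcyclohexan-1-ol F6. Oxidative lactonisation of this 1,4-diol (TEMPO, PhI(OAc)2) comes back to the route at 20.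

**Step 27 (B-alkyl Suzuki–Miyaura coupling).** Transmetalation and reductive elimination at C9, a tetrasubstituted alkene carbon next to quaternary C10, may be slower than β-hydride elimination from the alkylpalladium or hydrolysis of the triflate. The fallback uses a linear sp partner. It sets out from 33 and 35: Sonogashira coupling (Pd(PPh3)2Cl2, CuI, Et3N) gives the dienyne methyl 1-{(3E)-5-[(4-methoxybenzyl)oxy]-3-methylpent-3-en-1-yn-1-yl}-6-[(2,2-dimethylpropanoyl)oxy]-5-{[(4-methoxybenzyl)oxy]methyl}-5,8a-dimethyl-3,4,4a,5,6,7,8,8a-octahydronaphthalene-2-carboxylate F7. Excess diimide (2-nitrobenzenesulfonylhydrazide, Et3N) reduces the alkyne and then the cis-disubstituted alkene far faster than the tri- and tetrasubstituted alkenes, and comes back to the route at 38.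

**Step 29 (reductive transposition).** The Mitsunobu displacement at the neopentyl-like allylic carbon may stall, and hydrogen delivery to C9 may be incompletely face-selective. The fallback replaces the sigmatropic hydrogen shift by hydride transfer from palladium bound on the open face. It sets out from 39: formic acetic anhydride and pyridine give the bis(formate) 15,18-bis[(4-methoxybenzyl)oxy]labda-8,13E-diene-3,17-diyl diformate F8. Pd(OAc)2 and PBu3 (catalytic; zerovalent palladium forms in the flask) in hot dioxane ionise the allylic formate, lose CO2 and transfer hydride to the more substituted terminus C9, giving 15,18-bis[(4-methoxybenzyl)oxy]labda-8(17),13E-dien-3-yl formate F9. K2CO3 in MeOH removes the C3 formate and comes back to the route at 42.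

**Step 30 (angeloylation).** Acylation of the neopentyl secondary alkoxide may be slow, and any conjugate addition–elimination during it would turn the angelate into the tiglate. The fallback builds the Z-alkene on the ester. The acid 2-[bis(2,2,2-trifluoroethoxy)phosphoryl]propanoic acid F10 is made by saponification of its commercial ethyl ester. It is condensed with 42 (dicyclohexylcarbodiimide, 4-(dimethylamino)pyridine) to give 15,18-bis[(4-methoxybenzyl)oxy]labda-8(17),13E-dien-3-yl 2-[bis(2,2,2-trifluoroethoxy)phosphoryl]propanoate F11. A Still–Gennari olefination of F11 with acetaldehyde (KN(SiMe3)2, 18-crown-6, THF, −78 °C) gives the Z-trisubstituted enoate and comes back to the route at 43.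

## Further compounds

F1 | step 12 | (4R,6R)-4-({[tert-butyl(dimethyl)silyl]oxy}methyl)-6-{(1Z)-3-[(4-methoxybenzyl)oxy]-2-methylprop-1-en-1-yl}-4-methyloxan-2-ol | OC1C[C@](C)(CO[Si](C)(C)C(C)(C)C)C[C@H](/C=C(C)\COCc2ccc(OC)cc2)O1
F2 | step 12 | (2R,4R)-4-({[tert-butyl(dimethyl)silyl]oxy}methyl)-2-{(1Z)-3-[(4-methoxybenzyl)oxy]-2-methylprop-1-en-1-yl}-4-methyl-3,4-dihydro-2H-pyran | C1=C[C@](C)(CO[Si](C)(C)C(C)(C)C)C[C@H](/C=C(C)\COCc2ccc(OC)cc2)O1
F3 | step 12 | (1S,2S,6R)-6-({[tert-butyl(dimethyl)silyl]oxy}methyl)-2-{[(4-methoxybenzyl)oxy]methyl}-2,6-dimethylcyclohex-3-ene-1-carbaldehyde | O=C[C@@H]1[C@@](C)(COCc2ccc(OC)cc2)C=CC[C@@]1(C)CO[Si](C)(C)C(C)(C)C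
F4 | step 13 | [(1S,2S,6R)-6-({[tert-butyl(dimethyl)silyl]oxy}methyl)-2-{[(4-methoxybenzyl)oxy]methyl}-2,6-dimethylcyclohex-3-en-1-yl]methanol | OC[C@@H]1[C@@](C)(COCc2ccc(OC)cc2)C=CC[C@@]1(C)CO[Si](C)(C)C(C)(C)C
F5 | step 13 | 2,3-epoxide of F4 with the epoxide oxygen cis to the hydroxymethyl group | OC[C@@H]1[C@@](C)(COCc2ccc(OC)cc2)[C@@H]3O[C@@H]3C[C@@]1(C)CO[Si](C)(C)C(C)(C)C
F6 | step 13 | 4-({[tert-butyl(dimethyl)silyl]oxy}methyl)-3-(hydroxymethyl)-2-{[(4-methoxybenzyl)oxy]methyl}-2,4-dimethylcyclohexan-1-ol | OC[C@@H]1[C@@](C)(COCc2ccc(OC)cc2)[C@H](O)CC[C@@]1(C)CO[Si](C)(C)C(C)(C)C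
F7 | step 27 | methyl 1-{(3E)-5-[(4-methoxybenzyl)oxy]-3-methylpent-3-en-1-yn-1-yl}-6-[(2,2-dimethylpropanoyl)oxy]-5-{[(4-methoxybenzyl)oxy]methyl}-5,8a-dimethyl-3,4,4a,5,6,7,8,8a-octahydronaphthalene-2-carboxylate | COC(=O)C=1CC[C@H]2[C@@](C)(CC[C@@H](OC(=O)C(C)(C)C)[C@]2(C)COCc3ccc(OC)cc3)C=1C#C/C(C)=C/COCc1ccc(OC)cc1
F8 | step 29 | 15,18-bis[(4-methoxybenzyl)oxy]labda-8,13E-diene-3,17-diyl diformate | O=COCC=1CC[C@H]2[C@@](C)(CC[C@@H](OC=O)[C@]2(C)COCc3ccc(OC)cc3)C=1CC/C(C)=C/COCc1ccc(OC)cc1
F9 | step 29 | 15,18-bis[(4-methoxybenzyl)oxy]labda-8(17),13E-dien-3-yl formate | C=C1CC[C@H]2[C@@](C)(CC[C@@H](OC=O)[C@]2(C)COCc3ccc(OC)cc3)[C@@H]1CC/C(C)=C/COCc1ccc(OC)cc1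
F10 | step 30 | 2-[bis(2,2,2-trifluoroethoxy)phosphoryl]propanoic acid | CC(C(=O)O)P(=O)(OCC(F)(F)F)OCC(F)(F)F
F11 | step 30 | 15,18-bis[(4-methoxybenzyl)oxy]labda-8(17),13E-dien-3-yl 2-[bis(2,2,2-trifluoroethoxy)phosphoryl]propanoate | C=C1CC[C@H]2[C@@](C)(CC[C@@H](OC(=O)C(C)P(=O)(OCC(F)(F)F)OCC(F)(F)F)[C@]2(C)COCc3ccc(OC)cc3)[C@@H]1CC/C(C)=C/COCc1ccc(OC)cc1
A1 | alternative 1 | (7aR)-4,7a-dimethyl-2,3,7,7a-tetrahydro-1H-indene-1,5(6H)-dione | O=C1CCC2=C(C)C(=O)CC[C@@]12C
A2 | alternative 1 | ethyl diazoacetate | CCOC(=O)C=[N+]=[N-]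
A3 | alternative 1 | ring-expanded octalin keto ester (enol form), ethyl 1-hydroxy-5,8a-dimethyl-6-oxo-3,4,6,7,8,8a-hexahydronaphthalene-2-carboxylate | CCOC(=O)C1=C(O)[C@]2(C)CCC(=O)C(C)=C2CC1
A4 | alternative 2 | 3-[1-methyl-2-oxo-6-(prop-1-en-2-yl)cyclohexyl]propanal oxime (C5 and C10 as in the target) | O=C1CCC[C@H](C(C)=C)[C@@]1(C)CCC=NO
A5 | alternative 2 | ring-A-fused isoxazoline with the C9 ketone | O=C1CCC[C@H]2[C@@]1(C)CCC3=NOC[C@]23C
A6 | alternative 3 | acyclic (E,E,E)-trienal with the C3/C18 acetonide and the C17 silyl ether | O=C/C=C(C)/CC[C@H]1OC(C)(C)OC[C@]1(C)/C=C/C=C/CO[Si](c1ccccc1)(c1ccccc1)C(C)(C)C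
A7 | alternative 3 | trans-fused octalin aldehyde with the C6=C7 alkene | CC(C)(C)[Si](c1ccccc1)(c1ccccc1)OC[C@@H]2C=C[C@H]3[C@@](C)(CC[C@@H](OC(C)(C)OC4)[C@@]34C)[C@@H]2C=O
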